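**Plan**

Labels: ring A (on C7a) and ring G (on C8a) sit on the western dihydrofuran, which is fused to central ring B (C9b–C14b). Ring D (on C7b) sits on the eastern dihydrofuran, fused to ring C (C9c–C14c). Ring E is on C7c. The seven-membered ring is C8b–C9b–C10b–C7c–C8c–C9c–C10c.
Retrosynthesis: (1) eight O–CH3 bonds; (2) C8b–C10c and C7c–C10b together, with C8b raised to a ketone and C7c lowered to CH2, giving an open α-aryloxy ketone; (3) O–C7b; (4) C9b–C8b; (5) C7a–C8a.
Enabling feature: C10c and C9c are neighbours on ring C. Once C10c is bonded to C8b, the C7c–H of the C9c arm lies 1,5 to a C8b cation. C10c and C10b are each ortho to an ether oxygen and para to a second oxygen. The 2,4-dioxygenated ring E makes C7c both a hydride donor and a good cation, so the oxidation-level swap cancels itself and no helper has to be removed.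
Forward: western dihydrofuran, acylation at C9b, diazo transfer, and union with the ring C/E bibenzyl phenol through O–C7b. The eastern dihydrofuran and the seven-membered ring then form in one acid operation, followed by demethylation.
Stereochemistry: C8a comes from a chiral dirhodium catalyst and C7a from acid equilibration to trans. C7b of the open ketone comes from a chiral phosphoric acid and is relayed to C8b by the face-selective internal hydride shift. C7c and the final C7b configuration come from the thermodynamic funnel of the key step.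

Key step: step 12

Assumption: the sense of induction of Rh2(S-PTAD)4 (step 5) is taken as drawn; if it proves opposite, its mirror-image form is used. The enantiomer of the spiro phosphoric acid that gives 20 is used in step 11.

Step 1
Reactants: 1 4-bromo-2-fluoro-6-methoxybenzaldehyde; 2 4-methoxybenzyl alcohol
Product: 3 4-bromo-2-methoxy-6-[(4-methoxybenzyl)oxy]benzaldehyde
Conditions: NaH, DMF, 0 to 60 °C
Reagents that add atoms: none
Why: Nucleophilic aromatic substitution (addition–elimination) in which the fluoride ortho to the formyl group is the activated nucleofuge, while the bromide, a poor leaving group in this mechanism, is kept for step 7.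

Step 2
Reactants: 3 4-bromo-2-methoxy-6-[(4-methoxybenzyl)oxy]benzaldehyde; 4 3,5-dimethoxyphenylmagnesium bromide
Product: 5 rac-{4-bromo-2-methoxy-6-[(4-methoxybenzyl)oxy]phenyl}(3,5-dimethoxyphenyl)methanol
Conditions: THF, 0 °C; aq NH4Cl
Reagents that add atoms: none
Why: Grignard 1,2-addition to the aldehyde, which leaves the aryl bromide untouched at 0 °C; the racemic carbinol centre is erased in step 3.

Step 3
Reactants: 5 diaryl carbinol
Product: 6 {4-bromo-2-methoxy-6-[(4-methoxybenzyl)oxy]phenyl}(3,5-dimethoxyphenyl)methanone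
Conditions: Dess–Martin periodinane, CH2Cl2, 23 °C
Reagents that add atoms: none
Why: Dess–Martin oxidation of a secondary benzylic alcohol under neutral conditions that spare the 4-methoxybenzyl ether.

Step 4
Reactants: 6 diaryl ketone
Product: 7 hydrazone of ketone 6 (E/Z mixture)
Conditions: N2H4·H2O (excess), AcOH (cat.), n-BuOH, 120 °C, sealed tube
Reagents that add atoms: hydrazine, NN
Why: Condensation of a diaryl ketone with hydrazine, forced by heat and acid catalysis because both ortho positions of ring B are occupied; both hydrazone isomers converge in step 5.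

Step 5
Reactants: 7 hydrazone
Product: 9 (2R,3S)-6-bromo-3-(3,5-dimethoxyphenyl)-4-methoxy-2-(4-methoxyphenyl)-2,3-dihydrobenzofuran (cis), via diaryldiazomethane 8 (not isolated)
Conditions: MnO2, CH2Cl2, 0 °C, filtration; Rh2(S-PTAD)4 = dirhodium tetrakis[(S)-(1-adamantyl)(N-phthalimido)acetate] (1 mol %), CH2Cl2, 0 °C
Reagents that add atoms: none
Why: Hydrazone oxidation followed by enantioselective intramolecular C–H insertion of the donor/donor rhodium carbene into the doubly activated O–CH2–aryl bond (preferred over OCH3), in which the chiral carboxylate ligands set C8a as S and the concerted insertion gives the cis ring.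

Step 6
Reactants: 9 cis-dihydrobenzofuran
Product: 10 (2S,3S)-6-bromo-3-(3,5-dimethoxyphenyl)-4-methoxy-2-(4-methoxyphenyl)-2,3-dihydrobenzofuran (trans)
Conditions: CF3CO2H/CH2Cl2 1:4, 23 °C
Reagents that add atoms: none
Why: Acid-induced epimerisation at C7a by reversible heterolysis of the O–C7a bond (cation stabilised by ring A), which relaxes the cis ring to the more stable trans isomer under control of the untouched C8a centre.

Step 7
Reactants: 10 trans aryl bromide; 11 4-methoxyphenylacetyl chloride
Product: 14 1-[(2S,3S)-3-(3,5-dimethoxyphenyl)-4-methoxy-2-(4-methoxyphenyl)-2,3-dihydrobenzofuran-6-yl]-2-(4-methoxyphenyl)ethanone, via aryllithium 12 (not isolated), via arylzinc chloride 13 (not isolated)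
Conditions: n-BuLi, THF, −78 °C; ZnCl2, −78 to 0 °C; 11, Pd(PPh3)4 (5 mol %), 0 to 23 °C
Reagents that add atoms: none
Why: Bromine–lithium exchange, transmetalation to zinc and Negishi acylation under zerovalent palladium catalysis, chosen because the weakly basic arylzinc does not enolise the arylacetyl chloride; no stereocentre is touched.

Step 8
Reactants: 14 deoxybenzoin
Product: 15 2-diazo-1-[(2S,3S)-3-(3,5-dimethoxyphenyl)-4-methoxy-2-(4-methoxyphenyl)-2,3-dihydrobenzofuran-6-yl]-2-(4-methoxyphenyl)ethanone
Conditions: p-ABSA, DBU, MeCN, 0 to 23 °C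
Reagents that add atoms: 4-acetamidobenzenesulfonyl azide (p-ABSA), CC(=O)Nc1ccc(cc1)S(=O)(=O)N=[N+]=[N-]
Why: Regitz diazo transfer onto the acidic benzylic methylene of the aryl benzyl ketone.

Step 9
Reactants: 16 3-bromo-5-methoxyphenol; 17 1-ethynyl-2,4-dimethoxybenzene
Product: 18 3-[(2,4-dimethoxyphenyl)ethynyl]-5-methoxyphenol
Conditions: PdCl2(MeCN)2 (2 mol %), XPhos (6 mol %), Cs2CO3, MeCN, 80 °C
Reagents that add atoms: none
Why: Copper-free Sonogashira coupling, which tolerates the free phenol and joins rings C and E.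

Step 10
Reactants: 18 diarylalkyne
Product: 19 3-[2-(2,4-dimethoxyphenyl)ethyl]-5-methoxyphenol
Conditions: H2 (1 atm), Pd/C, EtOAc/MeOH, 23 °C
Reagents that add atoms: none
Why: Catalytic hydrogenation of the alkyne to the C8c–C7c ethano bridge, whose C7c–H later serves as the internal hydride source.

Step 11
Reactants: 15 α-diazoketone; 19 bibenzyl phenol
Product: 20 (2S)-2-{3-[2-(2,4-dimethoxyphenyl)ethyl]-5-methoxyphenoxy}-1-[(2S,3S)-3-(3,5-dimethoxyphenyl)-4-methoxy-2-(4-methoxyphenyl)-2,3-dihydrobenzofuran-6-yl]-2-(4-methoxyphenyl)ethanone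
Conditions: Rh2(O2CCPh3)4 (1 mol %), the appropriate enantiomer of 6,6'-bis(2,4,6-triisopropylphenyl)-SPINOL hydrogen phosphate (2 mol %), CHCl3, 25 °C, slow addition of 15
Reagents that add atoms: none
Why: Rhodium-carbene O–H insertion into the phenol with cooperative chiral phosphoric acid catalysis, in which the acid delivers the proton to one face of the enol (oxonium ylide) intermediate and so sets C7b as S independently of the distant C7a/C8a pair.

Step 12
Reactants: 20 α-aryloxy ketone
Product: 23 (7aS,8aS,7bS,8bS,7cS)-octa-O-methyl ether of the target, via tertiary carbinol 21 (not isolated), via cis isomer 22 (not isolated)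
Conditions: Tf2NH (1.5 equiv), (CF3)2CHOH/CH2Cl2 1:4, 0.005 M, −30 °C; then 40 °C
Reagents that add atoms: none
Why: Proposed new method: the acid first triggers the known opening move of α-aryloxy ketone cyclodehydration, attack of C10c (ortho to the ether oxygen, para to OMe) on the protonated C8b carbonyl (5-exo-trig), and carbinol 21 ionises to a C8b cation held coplanar with ring C. Because the arm on the neighbouring ring atom C9c holds the C7c–H bonds, activated by the ortho and para methoxy groups of ring E, 1,5 to this cation, a hydride should cross through a six-membered transition state (closest known type: 1,5-hydride shift/cyclisation of 2-(2-arylethyl)benzylidene malonates and of para-quinone methides), so that the carbonyl oxygen leaves as water, C8b gains its hydrogen and the charge reappears at C7c without any external reductant. C10b of ring B then closes the seven-membered ring on C7c (7-exo-trig with respect to the quinoid C7c=ring E bond), a Friedel–Crafts closure known from the acid cyclisation of dihydrobenzofuran stilbene dimers. Stereocontrol: at C8b the arm can reach the cation only on the face that bears H-7b, anti to ring D, so that (7bS)-20 is translated into (8bS) and the cis isomer 22 forms first; at C7c ring E takes the pseudo-axial position syn to H-8b, because the pseudo-equatorial one collides with O11b, and the reversible closure corrects errors; at C7b, warming allows reversible O–C7b heterolysis (cation stabilised by ring D) that funnels cis-22 into trans-23, while the already trans C7a/C8a pair is returned unchanged by the same process. Selectivity needed: C10c over C12c (para-methoxy activation, and only the C10c adduct can go on), C10b over C14b (O11b is tied back in a ring whereas the C13b methoxy group, buttressed by C12b, lies over C14b), and hydride transfer over loss of H-7b to the benzofuran, which the non-basic medium, a full equivalent of strong acid and the low starting temperature are meant to secure; benzofuran that does form can re-enter by protonation but without the C7b information.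

Step 13
Reactants: 23 octa-O-methyl ether
Product: 24 CNP0154774.1 (7aS,8aS,7bS,8bS,7cS)
Conditions: BBr3 (excess), CH2Cl2, −78 to 23 °C; MeOH/H2O
Reagents that add atoms: none
Why: Lewis-acid cleavage of aryl methyl ethers with boron tribromide; the benzylic C–O bonds may ionise reversibly, but both dihydrofurans are already trans and ring E is already pseudo-axial, so no centre should be scrambled.

**Compound list**

1 | 4-bromo-2-fluoro-6-methoxybenzaldehyde | COc1cc(Br)cc(F)c1C=O | starting material
2 | 4-methoxybenzyl alcohol | COc1ccc(CO)cc1 | starting material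
3 | 4-bromo-2-methoxy-6-[(4-methoxybenzyl)oxy]benzaldehyde | COc1ccc(COc2cc(Br)cc(OC)c2C=O)cc1 | intermediate
4 | 3,5-dimethoxyphenylmagnesium bromide | COc1cc(OC)cc([Mg]Br)c1 | starting material
5 | rac-{4-bromo-2-methoxy-6-[(4-methoxybenzyl)oxy]phenyl}(3,5-dimethoxyphenyl)methanol | COc1ccc(COc2cc(Br)cc(OC)c2C(O)c2cc(OC)cc(OC)c2)cc1 | intermediate
6 | {4-bromo-2-methoxy-6-[(4-methoxybenzyl)oxy]phenyl}(3,5-dimethoxyphenyl)methanone | COc1ccc(COc2cc(Br)cc(OC)c2C(=O)c2cc(OC)cc(OC)c2)cc1 | intermediate
7 | hydrazone of 6 (E/Z) | COc1ccc(COc2cc(Br)cc(OC)c2C(=NN)c2cc(OC)cc(OC)c2)cc1 | intermediate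
8 | diaryldiazomethane from 7 | COc1ccc(COc2cc(Br)cc(OC)c2C(=[N+]=[N-])c2cc(OC)cc(OC)c2)cc1 | intermediate
9 | (2R,3S)-6-bromo-3-(3,5-dimethoxyphenyl)-4-methoxy-2-(4-methoxyphenyl)-2,3-dihydrobenzofuran (cis) | COc1ccc([C@@H]2Oc3cc(Br)cc(OC)c3[C@@H]2c2cc(OC)cc(OC)c2)cc1 | intermediate
10 | (2S,3S)-6-bromo-3-(3,5-dimethoxyphenyl)-4-methoxy-2-(4-methoxyphenyl)-2,3-dihydrobenzofuran (trans) | COc1ccc([C@H]2Oc3cc(Br)cc(OC)c3[C@@H]2c2cc(OC)cc(OC)c2)cc1 | intermediate
11 | 4-methoxyphenylacetyl chloride | COc1ccc(CC(=O)Cl)cc1 | starting material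
12 | aryllithium from 10 | COc1ccc([C@H]2Oc3cc([Li])cc(OC)c3[C@@H]2c2cc(OC)cc(OC)c2)cc1 | intermediate
13 | arylzinc chloride from 12 | COc1ccc([C@H]2Oc3cc([Zn]Cl)cc(OC)c3[C@@H]2c2cc(OC)cc(OC)c2)cc1 | intermediate
14 | 1-[(2S,3S)-3-(3,5-dimethoxyphenyl)-4-methoxy-2-(4-methoxyphenyl)-2,3-dihydrobenzofuran-6-yl]-2-(4-methoxyphenyl)ethanone | COc1ccc([C@H]2Oc3cc(C(=O)Cc4ccc(OC)cc4)cc(OC)c3[C@@H]2c2cc(OC)cc(OC)c2)cc1 | intermediate
15 | 2-diazo derivative of 14 | COc1ccc([C@H]2Oc3cc(C(=O)C(=[N+]=[N-])c4ccc(OC)cc4)cc(OC)c3[C@@H]2c2cc(OC)cc(OC)c2)cc1 | intermediate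
16 | 3-bromo-5-methoxyphenol | COc1cc(O)cc(Br)c1 | starting material
17 | 1-ethynyl-2,4-dimethoxybenzene | C#Cc1ccc(OC)cc1OC | starting material
18 | 3-[(2,4-dimethoxyphenyl)ethynyl]-5-methoxyphenol | COc1cc(O)cc(C#Cc2ccc(OC)cc2OC)c1 | intermediate
19 | 3-[2-(2,4-dimethoxyphenyl)ethyl]-5-methoxyphenol | COc1cc(O)cc(CCc2ccc(OC)cc2OC)c1 | intermediate
20 | (7bS)-α-aryloxy ketone (full name in step 11) | COc1ccc([C@H]2Oc3cc(C(=O)[C@@H](Oc4cc(OC)cc(CCc5ccc(OC)cc5OC)c4)c4ccc(OC)cc4)cc(OC)c3[C@@H]2c2cc(OC)cc(OC)c2)cc1 | intermediate
21 | tertiary carbinol from C10c–C8b closure of 20 (7bS; C8b not assigned) | COc1ccc([C@H]2Oc3cc(C4(O)c5c(CCc6ccc(OC)cc6OC)cc(OC)cc5O[C@H]4c4ccc(OC)cc4)cc(OC)c3[C@@H]2c2cc(OC)cc(OC)c2)cc1 | intermediate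
22 | (7aS,8aS,7bR,8bS,7cS)-octa-O-methyl compound, eastern dihydrofuran cis (7b-epimer of 23) | COc1ccc([C@H]2Oc3c4c(cc(OC)c3[C@@H]2c2cc(OC)cc(OC)c2)[C@H]2c3c(cc(OC)cc3O[C@H]2c2ccc(OC)cc2)C[C@H]4c2ccc(OC)cc2OC)cc1 | intermediate
23 | (7aS,8aS,7bS,8bS,7cS)-octa-O-methyl ether of the target | COc1ccc([C@H]2Oc3c4c(cc(OC)c3[C@@H]2c2cc(OC)cc(OC)c2)[C@H]2c3c(cc(OC)cc3O[C@@H]2c2ccc(OC)cc2)C[C@H]4c2ccc(OC)cc2OC)cc1 | intermediate
24 | CNP0154774.1 | Oc1ccc([C@H]2Oc3c4c(cc(O)c3[C@@H]2c2cc(O)cc(O)c2)[C@H]2c3c(cc(O)cc3O[C@@H]2c2ccc(O)cc2)C[C@H]4c2ccc(O)cc2O)cc1 | target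

Total step count: 13. Longest linear sequence: 11 (steps 1–8 and 11–13).

**Steps most likely to fail**

(1) Step 12.
- What may go wrong: proton loss from C7b of the C8b cation may outrun the hydride shift. That drains material into the aromatic benzofuran and erodes the C7b-to-C8b relay, so the diastereomer with the opposite configuration at C7b, C8b and C7c would have to be separated. The hydride shift itself may also be too slow.
- Fallback (known reaction types, external hydride instead of the internal one): it sets out from 18 (with 15) and returns at 23. Alkyne 18 is semihydrogenated (H2, Pd/CaCO3 poisoned with Pb(OAc)2, quinoline) to (Z)-3-[2-(2,4-dimethoxyphenyl)ethenyl]-5-methoxyphenol F1. Rh2(OAc)4-catalysed O–H insertion of 15 into this phenol gives the stilbene-bearing α-aryloxy ketone F2. Bi(OTf)3 or TfOH in CH2Cl2 then effects cyclodehydration to the benzofuran and Markovnikov hydroarylation of the protonated stilbene by C10b. This gives the benzofuran-fused dibenzocycloheptadiene F3, whose C7c epimers are separated by chromatography. Ionic hydrogenation of the benzofuran (Et3SiH, CF3CO2H, CH2Cl2) leads to 23. Here protonation at C8b is reversible and settles syn to ring E, and C7b equilibrates to trans.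

(2) Step 4.
- What may go wrong: steric shielding of the carbonyl by the two ortho alkoxy groups may make condensation with hydrazine stall.
- Fallback (nitrosocarbamate route to hindered diaryldiazomethanes): it sets out from 5 and returns at 8. Carbinol 5 is condensed with ethyl carbamate (TsOH cat., MeCN) to ethyl N-(diarylmethyl)carbamate F4. This is N-nitrosated (NaNO2, Ac2O/AcOH, 0 °C) to the N-nitrosocarbamate F5. Treatment with KOt-Bu (THF, −20 °C) releases 8, which enters the rhodium stage of step 5.

(3) Step 13.
- What may go wrong: eightfold cleavage may stay incomplete. Prolonged exposure to the Lewis acid may also cause ionisation of the benzylic ethers followed by intermolecular alkylation.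
- Fallback: it sets out from 23 and returns at 24. It replaces electrophilic activation by SN2 attack at the methyl groups under non-ionising basic conditions (NaSEt, DMF, 130 °C, then acidification), and no new isolated compound is made.

**Further compounds**

F1 | step 12 | (Z)-3-[2-(2,4-dimethoxyphenyl)ethenyl]-5-methoxyphenol | COc1cc(O)cc(/C=C\c2ccc(OC)cc2OC)c1
F2 | step 12 | stilbene-bearing α-aryloxy ketone (C7b epimers) | COc1ccc([C@H]2Oc3cc(C(=O)C(Oc4cc(OC)cc(/C=C\c5ccc(OC)cc5OC)c4)c4ccc(OC)cc4)cc(OC)c3[C@@H]2c2cc(OC)cc(OC)c2)cc1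
F3 | step 12 | (7aS,8aS,7cS)-benzofuran-fused dibenzocycloheptadiene | COc1ccc([C@H]2Oc3c4c(cc(OC)c3[C@@H]2c2cc(OC)cc(OC)c2)-c2c(-c3ccc(OC)cc3)oc3cc(OC)cc(c23)C[C@H]4c2ccc(OC)cc2OC)cc1
F4 | step 4 | ethyl N-({4-bromo-2-methoxy-6-[(4-methoxybenzyl)oxy]phenyl}(3,5-dimethoxyphenyl)methyl)carbamate | CCOC(=O)NC(c1cc(OC)cc(OC)c1)c1c(OC)cc(Br)cc1OCc1ccc(OC)cc1
F5 | step 4 | N-nitroso derivative of the carbamate | CCOC(=O)N(N=O)C(c1cc(OC)cc(OC)c1)c1c(OC)cc(Br)cc1OCc1ccc(OC)cc1
F0 | step 13 | none | none
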